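## The problem

CNP0313563.1 is a diester built on a cyclopentane (iridoid numbering: ring C5–C6–C7–C8–C9). C9 carries the acylated CH2O group (C1), C8 a methyl (C10), C7 an acyloxy group, and C5 a 1,3-dihydroxypropan-2-yl group (C4 with C3 and C11). Both acyl groups are the same (3S,4E)-4-formyl-3-(2-oxoethyl)hex-4-enoyl arm. The four ring stereocentres alternate (C5 down, C9 up, C8 down, C7 up), so every vicinal pair is trans and each centre can be set from its neighbour. The two arm stereocentres are too remote for the ring to control and must come from a reagent or from the chiral pool. The molecule holds four aldehydes, two of them enals with an allylic stereocentre that base would epimerise or deconjugate. It also holds two alkyl esters and a free 1,3-diol, so the aldehydes have to appear last under neutral conditions and the arms have to be attached in masked form. The arms are the ring-opened, decarbomethoxylated form of the secoiridoid unit of oleuropein, whose C5 configuration and (E)-ethylidene group map onto them exactly. In the core, four hydroxyls must be told apart: two acylated (one with a defined configuration at C7) and two free. The feature that opens the core is that C8 and C9 are α and β to the oxygenated C7, and C5 is the other β position through C6. A 4-silyloxycyclopent-2-enone therefore already holds all five ring carbons, takes C1 at C9 and the methyl at C8 in one operation, and its silyloxy group on C5 serves first as the controlling stereocentre and then as a leaving group that lets the C4 unit enter.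

## Retrosynthesis

**Unveiling the aldehydes (21 from 20).** No core bond is cut. Each arm of target 21 is redrawn as the closed oleoside 11-methyl ester unit of bis-glucoside 20. The enal aldehyde is held in the glucosidic acetal and the saturated aldehyde in the β-alkoxyacrylate, whose methoxycarbonyl carbon is the only carbon to be excised. Acylation with a free dialdehyde acid would fail through lactol formation and self-condensation, and an acetal-protected arm would need its own asymmetric synthesis. The forward reaction, a Krapcho decarbomethoxylation in hot wet DMSO that also hydrolyses the acetal, must spare two alkyl esters and the free diol; the neutral medium allows that.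

**The two ester bonds (20 from 19, 18, 13 and 17).** Bis-glucoside 20 comes from the fully protected bis-ester 19 by one mild acid treatment. The secondary C7–O bond is cut with inversion (Mitsunobu), leading back to mono-ester 18 with the 7S alcohol. The primary acyl–O bond at C1 is cut next (Steglich), leading to diol 13 and acid 17. The 7S alcohol is the epimer a bulky hydride delivers reliably, and the inversion costs nothing because the ester has to be made anyway. The primary hydroxyl is acylated first so that it cannot attack the activated C7 from the face on which it sits. Diol 13 has no aldehyde, no ester and only two free hydroxyls of very different hindrance.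

**The arm (17 from 15 and 14).** Acid 17 is oleoside 11-methyl ester 15 with its four glucose hydroxyls silylated. Acid 15 is cut at the phenethyl ester bond of oleuropein 14. The vinylogous carbonate methyl ester and the glucoside must survive the saponification, which their low electrophilicity allows. Both arm stereocentres and both alkene geometries are thus bought, not made.

**Oxidation-state adjustment of the core (13 from 12, 11 and 9).** The acetonide of 13 is cut to tetraol 12, the 1,3-diol to the malonate of 11, and the C7 alcohol and C1 hydroxyl to the ketone and the C–Si bond of keto malonate 9. The forward sequence needs a face-selective ketone reduction controlled by the C8 methyl, a Tamao oxidation, a hydride reduction and a ketalisation that only the 1,3-diol can answer with a six-membered ring.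

**C5–C4 (9 from 6 and 7).** The bond between C5 and the malonate carbon is cut, giving dimethyl malonate 7 and enone 8. Enone 8 is not stored but generated from β-silyloxy ketone 6 by loss of silanol. The cut uses the silyloxy group twice and relays chirality from C9 to C5 (trans Michael addition). Adding the C4 unit before C1 would put the larger group next to the position to be alkylated.

**C9–C1 and C8–C10 (6 from 3, 2 and 4).** Both bonds are cut at once, giving (R)-4-silyloxycyclopentenone 3, silylmethyl Grignard reagent 2 and iodomethane 4. This is the key simplification: one commercial stereocentre, no ring construction. The forward step must add anti to the silyloxy group and methylate trans, faster than the enolate equilibrates.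

**The nucleophile (2 from 1).** The C–Mg bond of 2 is cut to commercial (chloromethyl)silane 1 and magnesium.

## Roads not taken

**Alternative 1:** The C8–C9 bond is cut. The acyclic keto ester A1 would be converted with LiN(i-Pr)2 into a dianion (ketone enolate at C8, ester enolate at C9) and oxidised with Fe(acac)3 (trivalent iron) to close cyclopentanone A2.
- Merits: the C4 unit is present from the start as its acetonide, C1 arrives at the ester oxidation state without silicon chemistry, and both new centres are epimerisable, so the all-trans product A2 is also the thermodynamic one. In these respects it is cleaner than the chosen plan.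
- Weak points: A1 carries the C5 stereocentre and needs an asymmetric synthesis of its own. Its ethyl ketone can be deprotonated on the C6 side as well as at C8, which feeds unproductive intermolecular coupling. Radical-type cross-coupling of two different enolates in one molecule is less predictable in yield and diastereoselectivity than a cuprate addition.
- Comparison: the chosen plan buys the ring and the first stereocentre and relies on two ionic steps of well-known selectivity. That is set against the earlier arrival of the diol unit in A2.

**Alternative 2:** The arm bonds between the stereocentre and the alkenyl carbon are cut in both arms. The bis-enoate A3 of the core would react twice with alkenylboronic acid A4 under [Rh(OH)(cod)]2 and BINAP (monovalent rhodium) to give the tetra-acetal A5.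
- Merits: the arms are fully synthetic, so the route does not depend on a natural glycoside and would give arm analogues or diastereomers by changing the ligand. The last step would be a mild acetal hydrolysis that frees the four aldehydes and the diol together. That ending is clearly gentler than the hot Krapcho step of the chosen plan.
- Weak points: A4 is an α-branched alkenylboron reagent with an allylic acetal, a class that transmetalates slowly and protodeboronates. Two catalyst-controlled additions must both be highly selective on a chiral core, and diastereomers of A5 that differ in one remote arm centre would be hard to separate. The γ-acetal enoate of A3 can isomerise under the basic conditions. The same core, with the same C7 inversion, is still needed.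
- Comparison: the chosen plan sets against the milder ending the certainty of arm configuration and (E)-geometry from oleuropein 14 and a two-step access to acid 17.

**Alternative 3:** The C7–C8 and C5–C9 bonds are cut. Cyclopentadiene A6 would add endo to imide A7 under the Cu(SbF6)2 complex of 2,2'-isopropylidenebis(4-tert-butyl-2-oxazoline) (divalent copper), giving norbornene A8. The alkene bridge would later be opened through a ketone and a Baeyer–Villiger oxidation.
- Merits: a catalytic enantioselective cycloaddition of a very reliable type sets C8 and C9 trans and fixes both bridgeheads in one step, without chiral-pool material.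
- Weak points: A8 is far from the core. The acyl group must be reduced to a methyl. The ketone must be placed on one specific alkene carbon of an unsymmetrical norbornene. The two-carbon chain left on C5 after cleavage lacks one carbon of the CH(CH2OH)2 unit. The Baeyer–Villiger oxygen arrives on C7 cis to the C8 substituent, so the same inversion as in the chosen plan is still required.
- Comparison: the cycloaddition is at least as dependable as the chosen key step, but the chosen plan reaches diol 13 in six steps, which this road cannot match.

Key step: step 2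

Remark on the chemistry (assumption): commercial oleuropein 14 is taken to be the natural (5S,8E) β-D-glucoside, and the Krapcho unveiling known for such secoiridoid glucosides is assumed to work on both arms of 20.

Step 1
Reactants: 1 (chloromethyl)dimethyl(propan-2-yloxy)silane
Product: 2 chloro{[dimethyl(propan-2-yloxy)silyl]methyl}magnesium
Conditions: Mg turnings, BrCH2CH2Br (cat.), THF, rt → reflux
Reagents that add atoms: magnesium, [Mg]
Why: Grignard formation by magnesium insertion into the primary C–Cl bond; the branched alkoxy group on silicon resists attack by the carbanion, so the reagent is a stable hydroxymethyl anion equivalent in THF.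

Step 2
Reactants: 3 (R)-4-(tert-butyldimethylsilyloxy)cyclopent-2-en-1-one; 2 chloro{[dimethyl(propan-2-yloxy)silyl]methyl}magnesium; 4 iodomethane
Product: 6 (2R,3R,4R)-4-(tert-butyldimethylsilyloxy)-3-{[dimethyl(propan-2-yloxy)silyl]methyl}-2-methylcyclopentan-1-one, via chloromagnesium enolate 5 (not isolated)
Conditions: 2 (1.3 equiv), CuI (10 mol %), LiCl (20 mol %), THF, −78 → −40 °C; then MeI (5 equiv), DMPU, −78 → −20 °C; NH4Cl (aq), −20 °C
Reagents that add atoms: none
Why: Grignard reagent 2 transmetalates to CuI to give a silylmethylcopper species (monovalent copper) that binds the enone face of 3 opposite the C5 silyloxy group, passes through a β-cuprio enolate (formally trivalent copper) and reductively eliminates to form C9–C1, leaving the regiodefined chloromagnesium enolate 5. DMPU then loosens the magnesium enolate so that excess MeI alkylates C8 by an SN2 reaction on the face opposite the new C9 substituent, forming C8–CH3. The closest known reaction type is the three-component coupling of 4-silyloxycyclopent-2-enones (organocopper conjugate addition, enolate alkylation), combined with the copper-catalysed conjugate addition of silylmethyl Grignard reagents as hydroxymethyl anion equivalents. No ring is closed; the purchased five-membered ring is kept. C9 is controlled by the C5 silyloxy stereocentre (1,2-induction, anti addition) and C8 by C9 (trans alkylation), so ketone 6 should be the trans,trans isomer. The step needs 1,4- over 1,2-addition (secured by copper), high facial selectivity (secured by the bulky silyloxy group next to the β-carbon) and C-methylation faster than enolate equilibration. The last point matters because a C6 enolate would expel silanolate, whereas enolate 5 cannot, its leaving group not being β to the nucleophilic carbon; low temperature, the polar additive, excess MeI and a cold quench are there to keep it so.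

Step 3
Reactants: 6 (2R,3R,4R)-4-(tert-butyldimethylsilyloxy)-3-{[dimethyl(propan-2-yloxy)silyl]methyl}-2-methylcyclopentan-1-one; 7 dimethyl malonate
Product: 9 dimethyl 2-[(1S,2S,3R)-2-{[dimethyl(propan-2-yloxy)silyl]methyl}-3-methyl-4-oxocyclopentyl]propanedioate, via enone 8 (not isolated)
Conditions: DBU (1.5 equiv), 7 (2 equiv), MeCN, 0 °C → rt
Reagents that add atoms: none
Why: DBU enolises the ketone toward C6 and the C5 silyloxy group leaves by E1cB elimination to give enone 8, to which the malonate anion adds in a Michael reaction at C5 on the face anti to the C9 silylmethyl group (1,2-induction, trans). C8 stays trans to C9 because that is the thermodynamic arrangement of this epimerisable α-centre, and consuming 8 as it forms limits γ-deprotonation.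

Step 4
Reactants: 9 dimethyl 2-[(1S,2S,3R)-2-{[dimethyl(propan-2-yloxy)silyl]methyl}-3-methyl-4-oxocyclopentyl]propanedioate
Product: 11 dimethyl 2-[(1R,2S,3R,4S)-4-hydroxy-2-(hydroxymethyl)-3-methylcyclopentyl]propanedioate, via silyl alcohol 10 (not isolated)
Conditions: LiBH(s-Bu)3 (1.3 equiv), THF, −78 °C; then MeOH, KHCO3, KF, 30% H2O2, 0 °C → rt
Reagents that add atoms: hydrogen peroxide, OO
Why: The bulky trialkylborohydride should attack the C7 ketone from the face opposite the adjacent C8 methyl and the C5 malonate, setting the 7S alcohol (hydroxyl cis to the methyl) without touching the esters at −78 °C. The peroxide work-up doubles as a Tamao oxidation, in which fluoride-activated silicon lets C1 migrate to oxygen, freeing the primary alcohol and destroying the borane.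

Step 5
Reactants: 11 dimethyl 2-[(1R,2S,3R,4S)-4-hydroxy-2-(hydroxymethyl)-3-methylcyclopentyl]propanedioate
Product: 12 2-[(1R,2S,3R,4S)-4-hydroxy-2-(hydroxymethyl)-3-methylcyclopentyl]propane-1,3-diol
Conditions: LiAlH4 (5 equiv), THF, 0 °C → reflux; Na2SO4·10H2O
Reagents that add atoms: none
Why: LiAlH4 reduction of both malonate esters to the 2-substituted propane-1,3-diol; no stereocentre is touched, and any bridged lactone formed between the cis C7 hydroxyl and a malonate ester would be reduced to the same tetraol.

Step 6
Reactants: 12 2-[(1R,2S,3R,4S)-4-hydroxy-2-(hydroxymethyl)-3-methylcyclopentyl]propane-1,3-diol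
Product: 13 (1S,2R,3S,4R)-4-(2,2-dimethyl-1,3-dioxan-5-yl)-3-(hydroxymethyl)-2-methylcyclopentan-1-ol
Conditions: Me2C(OMe)2 (1.2 equiv), PPTS (cat.), acetone, rt
Reagents that add atoms: 2,2-dimethoxypropane, COC(C)(C)OC
Why: Acid-catalysed transketalisation under thermodynamic control: only the propane-1,3-diol unit can close an unstrained six-membered 1,3-dioxane, whereas any other hydroxyl pair would need a seven- or eight-membered ring; mixed acyclic ketals revert on aqueous work-up.

Step 7
Reactants: 14 oleuropein
Product: 15 oleoside 11-methyl ester, 2-[(2S,3E,4S)-3-ethylidene-2-(β-D-glucopyranosyloxy)-5-(methoxycarbonyl)-3,4-dihydro-2H-pyran-4-yl]acetic acid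
Conditions: NaOH (0.2 M aq., 4 equiv), 0 °C → rt, Ar; then HCl to pH 3
Reagents that add atoms: sodium hydroxide, [Na+].[OH-]
Why: Chemoselective saponification: the saturated phenethyl ester is hydrolysed, while the methyl ester (a vinylogous carbonate deactivated by the ring enol ether oxygen) and the glucoside should be left. The arm stereocentre is not α to a carbonyl and the (E)-ethylidene group is unaffected.

Step 8
Reactants: 15 oleoside 11-methyl ester
Product: 17 2',3',4',6'-tetra-O-triethylsilyl oleoside 11-methyl ester (free acetic acid side chain), via triethylsilyl ester 16 (not isolated)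
Conditions: Et3SiCl (6 equiv), imidazole, DMF, 0 °C → rt; then aq. citric acid (pH 4), THF, 0 °C
Reagents that add atoms: chlorotriethylsilane, CC[Si](Cl)(CC)CC
Why: Exhaustive silylation of the four glucose hydroxyls and, transiently, of the acid; only the silyl ester is hydrolysed by water at mild pH. The remaining silyl ethers are stable to carbodiimide and Mitsunobu conditions and fall later to dilute acid.

Step 9
Reactants: 13 (1S,2R,3S,4R)-4-(2,2-dimethyl-1,3-dioxan-5-yl)-3-(hydroxymethyl)-2-methylcyclopentan-1-ol; 17 2',3',4',6'-tetra-O-triethylsilyl oleoside 11-methyl ester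
Product: 18 [(1S,2R,3S,5R)-5-(2,2-dimethyl-1,3-dioxan-5-yl)-3-hydroxy-2-methylcyclopentyl]methyl ester of acid 17 (acyl group on the primary oxygen, free 7S hydroxyl)
Conditions: 17 (1.05 equiv), DCC (1.2 equiv), DMAP (0.1 equiv), CH2Cl2, 0 °C
Reagents that add atoms: none
Why: Steglich esterification (carbodiimide activation, acylpyridinium transfer) should be selective for the unhindered primary C1 hydroxyl over the secondary C7 hydroxyl flanked by the cis methyl when one equivalent of acid is used at 0 °C; no stereocentre is involved.

Step 10
Reactants: 18 mono-ester with free 7S hydroxyl; 17 2',3',4',6'-tetra-O-triethylsilyl oleoside 11-methyl ester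
Product: 19 (1R,2R,3S,4R)-4-(2,2-dimethyl-1,3-dioxan-5-yl)-2-methyl-3-(acyloxymethyl)cyclopentyl ester, both acyl groups being that of acid 17 (bis-ester, 7R)
Conditions: 17 (1.5 equiv), PPh3 (2 equiv), DIAD (2 equiv), toluene, 0 °C → rt
Reagents that add atoms: none
Why: Mitsunobu esterification: the C7 oxyphosphonium is displaced by the carboxylate of 17 in an SN2 reaction, inverting 7S to the 7R acyloxy centre (trans to the C8 methyl) that the target requires. The C1 hydroxyl is already acylated and cannot cyclise onto C7.

Step 11
Reactants: 19 protected bis-ester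
Product: 20 bis(oleoside 11-methyl ester) diester of the core: 19 with eight free glucose hydroxyls and the free 1,3-diol
Conditions: AcOH/THF/H2O (3:1:1), 40 °C
Reagents that add atoms: none
Why: Mild aqueous acetic acid hydrolyses the eight triethylsilyl ethers and the 1,3-dioxane ketal, whereas the glucosidic acetals, the deactivated enol ethers and the alkyl esters should be stable at this acidity.

Step 12
Reactants: 20 bis-glucoside diol
Product: 21 CNP0313563.1, [(1S,2R,3R,5R)-5-(1,3-dihydroxypropan-2-yl)-2-methyl-3-{[(3S,4E)-4-formyl-3-(2-oxoethyl)hex-4-enoyl]oxy}cyclopentyl]methyl (3S,4E)-4-formyl-3-(2-oxoethyl)hex-4-enoate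
Conditions: NaCl (4 equiv), DMSO/H2O (10:1), 150 °C, Ar
Reagents that add atoms: water, O
Why: Krapcho unveiling as known for oleuropein-type secoiridoid glucosides: in hot wet DMSO the glucosidic acetal is hydrolysed, the hemiacetal opens to the enal and a formylacetate, and chloride and water remove the methoxycarbonyl group to leave the 2-oxoethyl aldehyde. The arm stereocentre is not α to a carbonyl, the ethylidene geometry is carried into the (E)-enal, and the neutral medium should spare the two alkyl esters.

## Compound list

1 | (chloromethyl)dimethyl(propan-2-yloxy)silane | CC(C)O[Si](C)(C)CCl | starting material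
2 | chloro{[dimethyl(propan-2-yloxy)silyl]methyl}magnesium | CC(C)O[Si](C)(C)C[Mg]Cl | intermediate
3 | (R)-4-(tert-butyldimethylsilyloxy)cyclopent-2-en-1-one | O=C1C=C[C@H](O[Si](C)(C)C(C)(C)C)C1 | starting material
4 | iodomethane | CI | starting material
5 | chloromagnesium (3R,4R)-4-(tert-butyldimethylsilyloxy)-3-{[dimethyl(propan-2-yloxy)silyl]methyl}-2-methylcyclopent-1-en-1-olate | CC(C)O[Si](C)(C)C[C@@H]1C(C)=C(O[Mg]Cl)C[C@H]1O[Si](C)(C)C(C)(C)C | intermediate
6 | (2R,3R,4R)-4-(tert-butyldimethylsilyloxy)-3-{[dimethyl(propan-2-yloxy)silyl]methyl}-2-methylcyclopentan-1-one | CC(C)O[Si](C)(C)C[C@@H]1[C@@H](C)C(=O)C[C@H]1O[Si](C)(C)C(C)(C)C | intermediate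
7 | dimethyl malonate (dimethyl propanedioate) | COC(=O)CC(=O)OC | starting material
8 | (4S,5R)-4-{[dimethyl(propan-2-yloxy)silyl]methyl}-5-methylcyclopent-2-en-1-one | CC(C)O[Si](C)(C)C[C@@H]1[C@@H](C)C(=O)C=C1 | intermediate
9 | dimethyl 2-[(1S,2S,3R)-2-{[dimethyl(propan-2-yloxy)silyl]methyl}-3-methyl-4-oxocyclopentyl]propanedioate | CC(C)O[Si](C)(C)C[C@@H]1[C@@H](C)C(=O)C[C@H]1C(C(=O)OC)C(=O)OC | intermediate
10 | dimethyl 2-[(1S,2S,3R,4S)-2-{[dimethyl(propan-2-yloxy)silyl]methyl}-4-hydroxy-3-methylcyclopentyl]propanedioate | CC(C)O[Si](C)(C)C[C@@H]1[C@@H](C)[C@@H](O)C[C@H]1C(C(=O)OC)C(=O)OC | intermediate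
11 | dimethyl 2-[(1R,2S,3R,4S)-4-hydroxy-2-(hydroxymethyl)-3-methylcyclopentyl]propanedioate | OC[C@@H]1[C@@H](C)[C@@H](O)C[C@H]1C(C(=O)OC)C(=O)OC | intermediate
12 | 2-[(1R,2S,3R,4S)-4-hydroxy-2-(hydroxymethyl)-3-methylcyclopentyl]propane-1,3-diol | OC[C@@H]1[C@@H](C)[C@@H](O)C[C@H]1C(CO)CO | intermediate
13 | (1S,2R,3S,4R)-4-(2,2-dimethyl-1,3-dioxan-5-yl)-3-(hydroxymethyl)-2-methylcyclopentan-1-ol | OC[C@@H]1[C@@H](C)[C@@H](O)C[C@H]1C2COC(C)(C)OC2 | intermediate
14 | oleuropein | C/C=C/1\[C@@H](C(=CO[C@H]1O[C@H]2[C@@H]([C@H]([C@@H]([C@H](O2)CO)O)O)O)C(=O)OC)CC(=O)OCCc3ccc(O)c(O)c3 | starting material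
15 | oleoside 11-methyl ester, 2-[(2S,3E,4S)-3-ethylidene-2-(β-D-glucopyranosyloxy)-5-(methoxycarbonyl)-3,4-dihydro-2H-pyran-4-yl]acetic acid | C/C=C/1\[C@@H](C(=CO[C@H]1O[C@H]2[C@@H]([C@H]([C@@H]([C@H](O2)CO)O)O)O)C(=O)OC)CC(=O)O | intermediate
16 | triethylsilyl ester of 2',3',4',6'-tetra-O-triethylsilyl oleoside 11-methyl ester | C/C=C/1\[C@@H](C(=CO[C@H]1O[C@H]2[C@@H]([C@H]([C@@H]([C@H](O2)CO[Si](CC)(CC)CC)O[Si](CC)(CC)CC)O[Si](CC)(CC)CC)O[Si](CC)(CC)CC)C(=O)OC)CC(=O)O[Si](CC)(CC)CC | intermediate
17 | 2',3',4',6'-tetra-O-triethylsilyl oleoside 11-methyl ester (free acid) | C/C=C/1\[C@@H](C(=CO[C@H]1O[C@H]2[C@@H]([C@H]([C@@H]([C@H](O2)CO[Si](CC)(CC)CC)O[Si](CC)(CC)CC)O[Si](CC)(CC)CC)O[Si](CC)(CC)CC)C(=O)OC)CC(=O)O | intermediate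
18 | [(1S,2R,3S,5R)-5-(2,2-dimethyl-1,3-dioxan-5-yl)-3-hydroxy-2-methylcyclopentyl]methyl ester of acid 17 | C/C=C/1\[C@@H](C(=CO[C@H]1O[C@H]2[C@@H]([C@H]([C@@H]([C@H](O2)CO[Si](CC)(CC)CC)O[Si](CC)(CC)CC)O[Si](CC)(CC)CC)O[Si](CC)(CC)CC)C(=O)OC)CC(=O)OC[C@@H]3[C@@H](C)[C@@H](O)C[C@H]3C4COC(C)(C)OC4 | intermediate
19 | (1R,2R,3S,4R)-4-(2,2-dimethyl-1,3-dioxan-5-yl)-2-methyl-3-(acyloxymethyl)cyclopentyl ester, both acyl groups from acid 17 | C/C=C/1\[C@@H](C(=CO[C@H]1O[C@H]2[C@@H]([C@H]([C@@H]([C@H](O2)CO[Si](CC)(CC)CC)O[Si](CC)(CC)CC)O[Si](CC)(CC)CC)O[Si](CC)(CC)CC)C(=O)OC)CC(=O)OC[C@@H]3[C@@H](C)[C@H](OC(=O)C[C@@H]5C(C(=O)OC)=CO[C@@H](O[C@H]6[C@@H]([C@H]([C@@H]([C@H](O6)CO[Si](CC)(CC)CC)O[Si](CC)(CC)CC)O[Si](CC)(CC)CC)O[Si](CC)(CC)CC)/C5=C/C)C[C@H]3C4COC(C)(C)OC4 | intermediate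
20 | (1R,2R,3S,4R)-4-(1,3-dihydroxypropan-2-yl)-2-methyl-3-(acyloxymethyl)cyclopentyl ester, both acyl groups from oleoside 11-methyl ester 15 | C/C=C/1\[C@@H](C(=CO[C@H]1O[C@H]2[C@@H]([C@H]([C@@H]([C@H](O2)CO)O)O)O)C(=O)OC)CC(=O)OC[C@@H]3[C@@H](C)[C@H](OC(=O)C[C@@H]5C(C(=O)OC)=CO[C@@H](O[C@H]6[C@@H]([C@H]([C@@H]([C@H](O6)CO)O)O)O)/C5=C/C)C[C@H]3C(CO)CO | intermediate
21 | CNP0313563.1, [(1S,2R,3R,5R)-5-(1,3-dihydroxypropan-2-yl)-2-methyl-3-{[(3S,4E)-4-formyl-3-(2-oxoethyl)hex-4-enoyl]oxy}cyclopentyl]methyl (3S,4E)-4-formyl-3-(2-oxoethyl)hex-4-enoate | C/C=C(/C=O)[C@@H](CC=O)CC(=O)OC[C@@H]1[C@@H](C)[C@H](OC(=O)C[C@H](CC=O)/C(C=O)=C\C)C[C@H]1C(CO)CO | target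

## Step count and risks

Total: 12 steps. Longest linear sequence: 10 steps (steps 1–6 and 9–12, from silane 1). The arm branch (steps 7 and 8) joins at step 9.

**Step 2 (key step).** Proton transfer between enolate 5 and the methylated ketone may outrun C-methylation, leading to loss of silanolate and to over-methylation, or the magnesium enolate may alkylate too slowly. Fallback: install the methyl first and replace enolate alkylation by protonation. Starting from 3, α-iodination (I2, pyridine, CH2Cl2) should give (R)-4-(tert-butyldimethylsilyloxy)-2-iodocyclopent-2-en-1-one F1. Negishi methylation (MeZnCl, Pd(PPh3)4, zerovalent palladium, THF, rt) should then give (R)-4-(tert-butyldimethylsilyloxy)-2-methylcyclopent-2-en-1-one F2. The same CuI-catalysed addition of 2 with an NH4Cl quench would return to the route at 6; any C8 epimer from kinetic protonation would be equilibrated to the trans ketone by the DBU of step 3.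

**Step 3.** DBU may remove the γ-hydrogen at C9 of enone 8, causing epimerisation or double-bond migration, before the malonate adds; a slow addition would also erode facial selectivity. Fallback: separate the two events and change the addition from base to Lewis acid catalysis. Starting from 6, silanol would be eliminated on basic Al2O3 in CH2Cl2 and enone 8 isolated. A Mukaiyama–Michael addition of methyl 3-methoxy-3-(trimethylsilyloxy)acrylate (Sc(OTf)3 cat., CH2Cl2, −78 °C) should give the silyl enol ether dimethyl 2-[(1S,4R,5S)-5-{[dimethyl(propan-2-yloxy)silyl]methyl}-4-methyl-3-(trimethylsilyloxy)cyclopent-2-en-1-yl]propanedioate F3. Hydrolysis on work-up returns to the route at 9.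

**Step 10.** The SN2 displacement at the secondary C7, flanked by the cis methyl, may be slower than elimination or than acylation of the reduced azo reagent, because acid 17 is bulky and only moderately acidic. Fallback: invert before any arm is attached, using a stronger acid. Starting from 13, a double Mitsunobu reaction with 4-nitrobenzoic acid (PPh3, DIAD, THF, acid in excess) should give [(1S,2R,3R,5R)-5-(2,2-dimethyl-1,3-dioxan-5-yl)-2-methyl-3-(4-nitrobenzoyloxy)cyclopentyl]methyl 4-nitrobenzoate F4. Methanolysis (K2CO3, MeOH) should give (1R,2R,3S,4R)-4-(2,2-dimethyl-1,3-dioxan-5-yl)-3-(hydroxymethyl)-2-methylcyclopentan-1-ol F5. A double Steglich esterification with 17 (2.4 equiv, DCC, DMAP) returns to the route at 19.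

**Step 12.** At 150 °C the glycoside cleavage may stay incomplete on one arm, or the freed 1,5-dialdehydes may undergo aldol condensation and the esters slow hydrolysis before both arms are unveiled. Fallback: split the unveiling into a mild and a short hot stage. Starting from 20, β-glucosidase (acetate buffer, pH 5, 37 °C) should give the bis-aglycone F6, that is 20 with both glucosyloxy groups replaced by hemiacetal hydroxyls. Decarbomethoxylation of this far more reactive formylacetate precursor in wet DMSO at 150 °C with short microwave heating returns to the route at 21.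

## Further compounds

F1 | step 2 | (R)-4-(tert-butyldimethylsilyloxy)-2-iodocyclopent-2-en-1-one | O=C1C(I)=C[C@H](O[Si](C)(C)C(C)(C)C)C1
F2 | step 2 | (R)-4-(tert-butyldimethylsilyloxy)-2-methylcyclopent-2-en-1-one | O=C1C(C)=C[C@H](O[Si](C)(C)C(C)(C)C)C1
F3 | step 3 | dimethyl 2-[(1S,4R,5S)-5-{[dimethyl(propan-2-yloxy)silyl]methyl}-4-methyl-3-(trimethylsilyloxy)cyclopent-2-en-1-yl]propanedioate | CC(C)O[Si](C)(C)C[C@@H]1[C@@H](C)C(O[Si](C)(C)C)=C[C@H]1C(C(=O)OC)C(=O)OC
F4 | step 10 | [(1S,2R,3R,5R)-5-(2,2-dimethyl-1,3-dioxan-5-yl)-2-methyl-3-(4-nitrobenzoyloxy)cyclopentyl]methyl 4-nitrobenzoate | O=C(OC[C@@H]1[C@@H](C)[C@H](OC(=O)c2ccc(cc2)[N+](=O)[O-])C[C@H]1C3COC(C)(C)OC3)c4ccc(cc4)[N+](=O)[O-]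
F5 | step 10 | (1R,2R,3S,4R)-4-(2,2-dimethyl-1,3-dioxan-5-yl)-3-(hydroxymethyl)-2-methylcyclopentan-1-ol | OC[C@@H]1[C@@H](C)[C@H](O)C[C@H]1C2COC(C)(C)OC2
F6 | step 12 | bis-aglycone: 20 with both β-D-glucopyranosyloxy groups replaced by hydroxyl (hemiacetals, anomeric configuration not defined) | C/C=C/1\[C@@H](C(=COC1O)C(=O)OC)CC(=O)OC[C@@H]3[C@@H](C)[C@H](OC(=O)C[C@@H]5C(C(=O)OC)=COC(O)/C5=C/C)C[C@H]3C(CO)CO
A1 | alternative 1 | methyl (3R)-3-(2,2-dimethyl-1,3-dioxan-5-yl)-5-oxoheptanoate | COC(=O)C[C@@H](CC(=O)CC)C1COC(C)(C)OC1
A2 | alternative 1 | methyl (1S,2R,5S)-5-(2,2-dimethyl-1,3-dioxan-5-yl)-2-methyl-3-oxocyclopentane-1-carboxylate (all-trans) | COC(=O)[C@@H]1[C@@H](C)C(=O)C[C@H]1C2COC(C)(C)OC2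
A3 | alternative 2 | [(1S,2R,3R,5R)-3-{[(E)-5,5-dimethoxypent-2-enoyl]oxy}-5-(2,2-dimethyl-1,3-dioxan-5-yl)-2-methylcyclopentyl]methyl (E)-5,5-dimethoxypent-2-enoate | COC(OC)C/C=C/C(=O)OC[C@@H]1[C@@H](C)[C@H](OC(=O)/C=C/CC(OC)OC)C[C@H]1C2COC(C)(C)OC2
A4 | alternative 2 | (E)-(1,1-dimethoxybut-2-en-2-yl)boronic acid | C/C=C(\B(O)O)C(OC)OC
A5 | alternative 2 | core acetonide bis[(3S,4E)-3-(2,2-dimethoxyethyl)-4-(dimethoxymethyl)hex-4-enoate] | C/C=C(/C(OC)OC)[C@@H](CC(OC)OC)CC(=O)OC[C@@H]1[C@@H](C)[C@H](OC(=O)C[C@H](CC(OC)OC)/C(C(OC)OC)=C\C)C[C@H]1C2COC(C)(C)OC2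
A6 | alternative 3 | cyclopenta-1,3-diene | C1=CCC=C1
A7 | alternative 3 | 3-[(E)-4-(tert-butyldiphenylsilyloxy)but-2-enoyl]-1,3-oxazolidin-2-one | CC(C)(C)[Si](c1ccccc1)(c1ccccc1)OC/C=C/C(=O)N1CCOC1=O
A8 | alternative 3 | endo-acyl, exo-silyloxymethyl norbornene imide, 3-{[3-exo-(tert-butyldiphenylsilyloxymethyl)bicyclo[2.2.1]hept-5-en-2-endo-yl]carbonyl}-1,3-oxazolidin-2-one | CC(C)(C)[Si](c1ccccc1)(c1ccccc1)OC[C@@H]2[C@@H](C(=O)N3CCOC3=O)[C@H]4C=C[C@@H]2C4
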